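Each hand is half of the substrate charged, so a product reading in percent, doubled, gives the part of that hand's own charge turned into product, and without exchange that is also the part gone from that charge. Here is what is known and asked:

in all of them: left-handed substrate 30 mM; right-handed substrate 30 mM; partner 120 mM; racemization catalyst 0.60 mM; added ligand 2.6 mM

|  | impurity | remark | time |
|---|---|---|---|
| red | 0.074 mM | run made earlier |  |
| violet | 0.17 mM | run made earlier |  |
| flask | 0.11 mM |  | 12 h |

| run | time / h | left-handed product / % | right-handed product / % |
|---|---|---|---|
| red | 1.00 | 4 | 3 |
| red | 3.00 | 14 | 6 |
| red | 6.00 | 23 | 10 |
| red | 8.00 | 29 | 12 |
| red | 12.0 | 34 | 16 |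
| violet | 1.00 | 6 | 1 |
| violet | 3.00 | 16 | 9 |
| violet | 6.00 | 25 | 9 |
| violet | 8.00 | 28 | 12 |
| violet | 12.0 | 34 | 14 |

(each reading ± 1.5 percentage points)

- partner is single-handed; left-handed substrate and right-handed substrate are mirror images of each other, charged as a racemate, each of them at the stated concentration
- steps thought possible: partner + left-handed substrate -> left-handed product; partner + right-handed substrate -> right-handed product; left-handed substrate + racemization catalyst <-> right-handed substrate + racemization catalyst; racemization catalyst + impurity -> spent catalyst A; racemization catalyst -> spent catalyst B; racemization catalyst + added ligand <-> idle complex
- an excess is the difference of the two amounts in percent of their sum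
- an excess is below zero if the other one leads
- the handed part of partner does not stay in what it makes, so the products of the two hands are mirror images too

* left-handed product and right-handed product together, in percent of the left-handed substrate and right-handed substrate charged together, at 12 h
* excess of left-handed product over right-handed product in the product at 12 h
* whether the exchange between left-handed substrate and right-handed substrate keeps pace with the reaction: how far the product's excess at 12 h gets from its value without exchange to its value with instant exchange (above 80% keeps pace, below 20% hardly takes part, else lags behind)

In the first instants the impurity can take catalyst, one for one: its charge is 12.3% of the catalyst in the red run and 28.3% in the violet run. Yet at 12.0 h left-handed product reads 34% in the red run and 34% in the violet run. The flask's impurity lies between the two, so I read the flask from both runs pooled.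

In the middle both hands draw on the same partner, charged at twice what the two hands together can use. Without exchange the partner therefore cancels from this ratio:

s = ln(c left-handed substrate / its charge) / ln(c right-handed substrate / its charge)

pooled at 6.00 h: s = 3.10, product ratio 2.53

pooled at 12.0 h: s = 3.19, product ratio 2.27

This s, the selectivity factor, is the logarithm of what remains of one hand's charge over the same for the other. Instant exchange keeps the two substrates equal and so holds the product ratio flat. Towards the end, though, the ratio falls while s stays close. With a scatter of 1.5 percentage points this is a reading, not a proof, but I expect exchange to hardly take part.

The forecast gives 49%, an excess of 39%, and "lags behind", saying “Exchange is probably partial”. I accept its two numbers and differ on the pace.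

The flask gives 51.6%, an excess of 35.6%, and "hardly takes part", at 4.6% of the way.

    partner + left-handed substrate → left-handed product (k = 0.972 L mol⁻¹ h⁻¹)
    partner + right-handed substrate → right-handed product (k = 0.334 L mol⁻¹ h⁻¹)
    left-handed substrate + racemization catalyst ⇌ right-handed substrate + racemization catalyst, rate k3*[racemization catalyst]*[left-handed substrate] forward; the back reaction follows from the equilibrium constant (k = 91.4 L mol⁻¹ h⁻¹)
    racemization catalyst + impurity → spent catalyst A (k = 2.28 × 10⁵ L mol⁻¹ h⁻¹)
    racemization catalyst → spent catalyst B (k = 0.0463 h⁻¹)
    racemization catalyst + added ligand ⇌ idle complex, settled at all times (K = 2890 L mol⁻¹)

At 12.0 h the flask keeps 32% of its left-handed substrate charge and 65% of its right-handed substrate charge, so s is 2.68. The neighbour charged with 72 mM of partner reaches 35.8% with an excess of 40.8%. Applied to the 78% of its right-handed substrate charge left in the neighbour, that s gives 50.7% of the left-handed substrate charge left, and the neighbour keeps 51%.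

(The runs come from a simulation with made-up constants; scatter was added.)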